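Numbering: ring A is the guaiacyl ring (C1–C6), the side chain is C7–C9, and ring B is the acetosyringone ring (C1'–C6'), tied to C8 through the oxygen on C4'.
Enabling feature: the carbinol carbon C7 bears only H, OH, C1 of ring A and the oxygenated stereocentre C8. Cutting C7–C1 therefore leaves a ring A aryl nucleophile and an aldehyde whose adjacent C8–OAr bond can steer the addition.
Retrosynthetic cuts: first C7–C1 (aryl metal plus 2-aryloxy aldehyde), then C8–O (phenol plus 2-hydroxy ester). Both arene rings are bought and no ring of the target has to be built.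
Forward order: the ring B phenol (acetyl masked as a dioxolane) is etherified with the C7–C9 glycerate unit, the ester is taken down to the aldehyde, ring A is added as its aryltitanium reagent, and one global deprotection finishes the route.
Stereochemistry: C8 stems from methyl (R)-glycerate acetonide and is inverted once (R to S) in the Mitsunobu etherification. C7 (R) is induced by C8 in a non-chelated Felkin–Anh addition that gives the 7,8-anti (erythro) pair.

Key step: step 8

Step 1
Reactants: 1 acetosyringone [1-(4-hydroxy-3,5-dimethoxyphenyl)ethan-1-one]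
Product: 2 acetosyringone ethylene ketal [2,6-dimethoxy-4-(2-methyl-1,3-dioxolan-2-yl)phenol]
Conditions: HOCH2CH2OH (5 equiv), p-TsOH·H2O (5 mol %), toluene, Dean–Stark, reflux; Et3N quench
Reagents that add atoms: ethylene glycol, OCCO
Why: Acid-catalysed ketalisation with azeotropic removal of water should drive the aryl methyl ketone to its 1,3-dioxolane, the phenol being inert to these conditions and the basic quench keeping the acid-labile aryl ketal intact.

Step 2
Reactants: 3 methyl (R)-2,2-dimethyl-1,3-dioxolane-4-carboxylate
Product: 4 methyl (R)-2,3-dihydroxypropanoate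
Conditions: AcOH–H2O (4:1), rt; toluene azeotrope
Reagents that add atoms: none
Why: Acid-catalysed acetonide hydrolysis should free the 1,2-diol without touching the methyl ester or any bond at the stereocentre, so the R configuration of the chiral pool is carried over unchanged.

Step 3
Reactants: 4 methyl (R)-2,3-dihydroxypropanoate
Product: 5 methyl (R)-3-(tert-butyldimethylsilyloxy)-2-hydroxypropanoate
Conditions: TBSCl (1.05 equiv), imidazole, CH2Cl2, 0 °C
Reagents that add atoms: tert-butyldimethylsilyl chloride (TBSCl), CC(C)(C)[Si](C)(C)Cl
Why: Regioselective silylation should take place at the unhindered primary hydroxyl, because the secondary hydroxyl is more crowded and is deactivated by the adjacent ester.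

Step 4
Reactants: 5 methyl (R)-3-(tert-butyldimethylsilyloxy)-2-hydroxypropanoate; 2 acetosyringone ethylene ketal
Product: 6 methyl (S)-3-(tert-butyldimethylsilyloxy)-2-[2,6-dimethoxy-4-(2-methyl-1,3-dioxolan-2-yl)phenoxy]propanoate
Conditions: PPh3, DIAD (1.3 equiv each), THF (concentrated), 0 °C to rt
Reagents that add atoms: none
Why: In this Mitsunobu etherification the secondary hydroxyl is activated as its oxyphosphonium salt and displaced by the phenoxide in an SN2 process that the flanking ester accelerates, so C8 should be inverted cleanly from R to S, a behaviour well established for 2-hydroxy esters and 2,6-dimethoxyphenols.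

Step 5
Reactants: 6 methyl (S)-3-(tert-butyldimethylsilyloxy)-2-[2,6-dimethoxy-4-(2-methyl-1,3-dioxolan-2-yl)phenoxy]propanoate
Product: 7 (S)-3-(tert-butyldimethylsilyloxy)-2-[2,6-dimethoxy-4-(2-methyl-1,3-dioxolan-2-yl)phenoxy]propanal
Conditions: iBu2AlH (1.1 equiv), CH2Cl2, −78 °C; aqueous potassium sodium tartrate, −78 °C to rt; used at once without chromatography
Reagents that add atoms: none
Why: In this partial ester reduction with iBu2AlH the tetrahedral aluminium hemiacetal, stabilised by the neighbouring aryloxy oxygen, should persist at −78 °C until hydrolysis so that reduction stops at the aldehyde, while the near-neutral cold work-up and immediate use protect the C8 stereocentre.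

Step 6
Reactants: 8 4-bromo-2-methoxyphenol
Product: 9 (4-bromo-2-methoxyphenoxy)(tert-butyl)dimethylsilane
Conditions: TBSCl (1.1 equiv), imidazole, DMF, rt
Reagents that add atoms: tert-butyldimethylsilyl chloride (TBSCl), CC(C)(C)[Si](C)(C)Cl
Why: Routine silylation of a phenol gives an aryl silyl ether that tolerates magnesium and aryl metal chemistry and later falls to the same fluoride treatment as the C9 silyl ether, which makes a separate phenol deprotection unnecessary.

Step 7
Reactants: 9 (4-bromo-2-methoxyphenoxy)(tert-butyl)dimethylsilane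
Product: 10 [4-(tert-butyldimethylsilyloxy)-3-methoxyphenyl]magnesium bromide (titrated THF solution)
Conditions: Mg turnings (I2-activated), THF, reflux
Reagents that add atoms: magnesium, [Mg]
Why: Grignard formation by insertion of magnesium into the aryl C–Br bond should proceed normally, since the methyl ether and the hindered aryl silyl ether are inert to the reagent.

Step 8
Reactants: 10 [4-(tert-butyldimethylsilyloxy)-3-methoxyphenyl]magnesium bromide; 7 (S)-3-(tert-butyldimethylsilyloxy)-2-[2,6-dimethoxy-4-(2-methyl-1,3-dioxolan-2-yl)phenoxy]propanal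
Product: 12 (1R,2S)-3-(tert-butyldimethylsilyloxy)-1-[4-(tert-butyldimethylsilyloxy)-3-methoxyphenyl]-2-[2,6-dimethoxy-4-(2-methyl-1,3-dioxolan-2-yl)phenoxy]propan-1-ol, via aryltitanium triisopropoxide 11 (not isolated)
Conditions: 10 (1.5 equiv), ClTi(OiPr)3 (1.5 equiv), THF, −78 to −30 °C; then 7, −78 to −20 °C; aqueous NH4Cl
Reagents that add atoms: chlorotitanium triisopropoxide, CC(C)O[Ti](Cl)(OC(C)C)OC(C)C (supplies the Ti(OiPr)3 unit of 11; none of its atoms remain in 12)
Why: ClTi(OiPr)3 takes over the aryl group of 10 by salt metathesis to give the weakly basic, weakly Lewis acidic aryltitanium 11, which binds the aldehyde oxygen of 7 and passes its aryl group to the carbonyl carbon through a compact four-centre transition state, forging C7–C1 and, after hydrolysis of the titanium alkoxide, the C7 carbinol. The closest known reaction type is the non-chelation-controlled 1,2-addition of organotitanium triisopropoxides to 2-alkoxy aldehydes; no ring is closed. C7 is the only new stereocentre and is governed by C8 through the polar Felkin–Anh (equally the Cornforth) arrangement: the C8–OAr bond stands perpendicular to the carbonyl plane, the aryl group approaches anti to it along the Bürgi–Dunitz path past the C8 hydrogen, and the Re face of the (S)-aldehyde is attacked, which gives 7R and thus the 7,8-anti (erythro) pair. The step needs 1,2-anti facial selectivity, which is secured by the three isopropoxide ligands that leave titanium unable to bridge two oxygens, by the bulky and poorly donating silyl ether on C9 and by the hindered, weakly basic aryloxy oxygen on C8. It also needs addition to outrun enolisation, since deprotonation at C8 would racemise the aldehyde or expel the C9 silyloxide, and the low basicity of 11 at low temperature provides for that. The dioxolane keeps the ring B acetyl group out of reach, and both silyl ethers are inert to the reagent.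

Step 9
Reactants: 12 (1R,2S)-3-(tert-butyldimethylsilyloxy)-1-[4-(tert-butyldimethylsilyloxy)-3-methoxyphenyl]-2-[2,6-dimethoxy-4-(2-methyl-1,3-dioxolan-2-yl)phenoxy]propan-1-ol
Product: 14 1-{4-[(1R,2S)-1,3-dihydroxy-1-(4-hydroxy-3-methoxyphenyl)propan-2-yl]oxy-3,5-dimethoxyphenyl}ethan-1-one (CNP0242981.1), via desilylated ketal triol 13 (not isolated)
Conditions: nBu4NF (2.5 equiv), THF, 0 °C; then 1 M aqueous HCl, rt, short contact time
Reagents that add atoms: water, O
Why: Fluoride-mediated desilylation should free the ring A phenol and the C9 hydroxyl while ring B is still electron-rich and hence immune to alkoxide-triggered Smiles-type aryl migration, and the brief dilute-acid hydrolysis of the very labile aryl methyl ketal then unveils the acetyl group under conditions too mild to ionise the C7 benzylic alcohol, so both stereocentres persist.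

Compound list
1 | acetosyringone, 1-(4-hydroxy-3,5-dimethoxyphenyl)ethan-1-one | COc1cc(C(C)=O)cc(OC)c1O | starting material
2 | 2,6-dimethoxy-4-(2-methyl-1,3-dioxolan-2-yl)phenol | COc1cc(C2(C)OCCO2)cc(OC)c1O | intermediate
3 | methyl (R)-2,2-dimethyl-1,3-dioxolane-4-carboxylate | COC(=O)[C@H]1COC(C)(C)O1 | starting material
4 | methyl (R)-2,3-dihydroxypropanoate | COC(=O)[C@H](O)CO | intermediate
5 | methyl (R)-3-(tert-butyldimethylsilyloxy)-2-hydroxypropanoate | COC(=O)[C@H](O)CO[Si](C)(C)C(C)(C)C | intermediate
6 | methyl (S)-3-(tert-butyldimethylsilyloxy)-2-[2,6-dimethoxy-4-(2-methyl-1,3-dioxolan-2-yl)phenoxy]propanoate | COC(=O)[C@H](CO[Si](C)(C)C(C)(C)C)Oc1c(OC)cc(C2(C)OCCO2)cc1OC | intermediate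
7 | (S)-3-(tert-butyldimethylsilyloxy)-2-[2,6-dimethoxy-4-(2-methyl-1,3-dioxolan-2-yl)phenoxy]propanal | O=C[C@H](CO[Si](C)(C)C(C)(C)C)Oc1c(OC)cc(C2(C)OCCO2)cc1OC | intermediate
8 | 4-bromo-2-methoxyphenol | COc1cc(Br)ccc1O | starting material
9 | (4-bromo-2-methoxyphenoxy)(tert-butyl)dimethylsilane | COc1cc(Br)ccc1O[Si](C)(C)C(C)(C)C | intermediate
10 | [4-(tert-butyldimethylsilyloxy)-3-methoxyphenyl]magnesium bromide | COc1cc([Mg]Br)ccc1O[Si](C)(C)C(C)(C)C | intermediate
11 | [4-(tert-butyldimethylsilyloxy)-3-methoxyphenyl]titanium triisopropoxide | COc1cc([Ti](OC(C)C)(OC(C)C)OC(C)C)ccc1O[Si](C)(C)C(C)(C)C | intermediate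
12 | (1R,2S)-3-(tert-butyldimethylsilyloxy)-1-[4-(tert-butyldimethylsilyloxy)-3-methoxyphenyl]-2-[2,6-dimethoxy-4-(2-methyl-1,3-dioxolan-2-yl)phenoxy]propan-1-ol | COc1cc([C@@H](O)[C@H](CO[Si](C)(C)C(C)(C)C)Oc2c(OC)cc(C3(C)OCCO3)cc2OC)ccc1O[Si](C)(C)C(C)(C)C | intermediate
13 | (1R,2S)-2-[2,6-dimethoxy-4-(2-methyl-1,3-dioxolan-2-yl)phenoxy]-1-(4-hydroxy-3-methoxyphenyl)propane-1,3-diol | COc1cc([C@@H](O)[C@H](CO)Oc2c(OC)cc(C3(C)OCCO3)cc2OC)ccc1O | intermediate
14 | 1-{4-[(1R,2S)-1,3-dihydroxy-1-(4-hydroxy-3-methoxyphenyl)propan-2-yl]oxy-3,5-dimethoxyphenyl}ethan-1-one | COc1cc([C@@H](O)[C@H](CO)Oc2c(OC)cc(C(C)=O)cc2OC)ccc1O | target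

Total step count: 9. Longest linear sequence: 6 steps (steps 2, 3, 4, 5, 8 and 9, from 3 to 14).

Steps most likely to fail

Step 8 is the riskiest. Facial selectivity may be poor if the magnesium salt and the ortho-methoxy oxygens of ring B open a competing chelated pathway. The fallback sets out from 12 of unsatisfactory purity at C7 and comes back to 12. It moves the stereo-determining event from C–C bond formation to hydride delivery, while the C7–C1 bond still stems from the aryl addition. Oxidation with Dess–Martin periodinane (NaHCO3-buffered, CH2Cl2, 0 °C) erases C7 and should give (S)-3-(tert-butyldimethylsilyloxy)-1-[4-(tert-butyldimethylsilyloxy)-3-methoxyphenyl]-2-[2,6-dimethoxy-4-(2-methyl-1,3-dioxolan-2-yl)phenoxy]propan-1-one F1. Reduction with Zn(BH4)2 in Et2O at −78 to −20 °C then relies on chelation control. Zinc ties the carbonyl oxygen and the C8 aryloxy oxygen into a five-membered chelate, and hydride enters from the side of the C8 hydrogen. For a ketone this mode leads to the same 7R,8S-anti alcohol 12.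

Step 4 comes second. Displacement by the doubly ortho-substituted phenol may be sluggish, so that the activated alcohol is consumed in other ways or stereochemical fidelity at C8 erodes. The fallback sets out from 5 and comes back at 6, and it replaces the redox condensation by an SN2 reaction on a preformed sulfonate. Treatment with Tf2O and 2,6-lutidine (CH2Cl2, −78 °C) should give methyl (R)-3-(tert-butyldimethylsilyloxy)-2-(trifluoromethylsulfonyloxy)propanoate F2. The caesium phenoxide of 2 (Cs2CO3, MeCN, 0 °C) then displaces the triflate with inversion to 6.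

Step 5 comes third. The reduction may run on to the alcohol, or C8 may lose its integrity (epimerisation, loss of the C9 silyloxide) during work-up of the sensitive aldehyde. The fallback sets out from 6 and comes back at 7 by way of a lower oxidation level. Complete reduction with LiBH4 (Et2O–THF, 0 °C) should give the stable, storable (R)-3-(tert-butyldimethylsilyloxy)-2-[2,6-dimethoxy-4-(2-methyl-1,3-dioxolan-2-yl)phenoxy]propan-1-ol F3. Its descriptor changes only because the priorities of the two CH2O arms change. Non-basic oxidation with Dess–Martin periodinane (NaHCO3, CH2Cl2, 0 °C) directly before step 8 then delivers 7.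

Further compounds
F1 | step 8 | (S)-3-(tert-butyldimethylsilyloxy)-1-[4-(tert-butyldimethylsilyloxy)-3-methoxyphenyl]-2-[2,6-dimethoxy-4-(2-methyl-1,3-dioxolan-2-yl)phenoxy]propan-1-one | COc1cc(C(=O)[C@H](CO[Si](C)(C)C(C)(C)C)Oc2c(OC)cc(C3(C)OCCO3)cc2OC)ccc1O[Si](C)(C)C(C)(C)C
F2 | step 4 | methyl (R)-3-(tert-butyldimethylsilyloxy)-2-(trifluoromethylsulfonyloxy)propanoate | COC(=O)[C@H](OS(=O)(=O)C(F)(F)F)CO[Si](C)(C)C(C)(C)C
F3 | step 5 | (R)-3-(tert-butyldimethylsilyloxy)-2-[2,6-dimethoxy-4-(2-methyl-1,3-dioxolan-2-yl)phenoxy]propan-1-ol | OC[C@H](CO[Si](C)(C)C(C)(C)C)Oc1c(OC)cc(C2(C)OCCO2)cc1OC
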